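Remark: compounds 1 and 6 are taken to be purchasable. The target has no stereogenic element, so no SMILES here needs a stereodescriptor.

## Structural features

The target 11 (C18H6Br8O6) is a linear tris-arene: a central ring B is joined through two diaryl ether oxygens to two identical outer rings A and C, and the two halves are related by the inversion centre of ring B. There is no stereocentre, so no stereocentres stand next to each other and nothing has to be set or kept in that respect. Ring B is hexasubstituted and has no C–H bond: C1 and C4 carry the ether oxygens, C2 and C5 free hydroxyls, C3 and C6 bromine, so each ether oxygen sits between a hydroxyl and a bromine. Each outer ring is a 2,3,5-tribromo-4-hydroxyphenoxy group with the ether carbon C1', the only ring hydrogen at C2', bromine at C3', C5' and C6', and a hydroxyl at C4' that is para to C1' and flanked by two bromines. Fragile points are the electron-rich hydroquinone of ring B, which is easily oxidised to a quinone, the acidic polybromophenols, which can lose or shift bromine under electrophilic or strongly acidic conditions, and the eight C–Br bonds, which exclude palladium, nickel, organolithium and hydrogenolysis chemistry once they are in place. The real difficulty lies in the two tri-ortho-substituted diaryl ether links, each of which must be made at one defined oxygen of a polyoxygenated ring, and in placing eight bromines and four free hydroxyls without any isomer. The key step exploits the para relation of C1' and C4' in rings A and C, which is the footprint of a 4-oxocyclohexadienylidene that has inserted into an O–H bond, and the oxygen pattern C1, C2, C4, C5 of ring B, which lets both ether oxygens be supplied by an intact, fully substituted ring B.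

## Logic of the disconnections

11 is first traced back to 10 by writing the hydroxyls on C2 and C5 of ring B as methyl ethers; in the forward sense two O–CH3 bonds are cut. The reason is that with these two oxygens capped, only O1 and O4 of ring B are free one stage earlier, so the four oxygens of ring B are told apart. Nothing is gained in size, but the regiochemical problem on ring B disappears. The demand is a dealkylation that spares two diaryl ethers, eight C–Br bonds and an oxidisable hydroquinone.

10 is then cut at the two O–C1' bonds, between each ring B oxygen and the outer-ring carbon, and not at the ring B carbon–oxygen bonds. This gives 8, which holds ring B with all six substituents, and two molecules of 5, in which the later C1' is the diazo-bearing carbon of a cyclohexadienone. In one sentence: two carbenes from 5 are inserted into the two free O–H bonds of the fully substituted hydroquinone 8. The cut is placed here because the C4' hydroxyl para to C1' is what the carbene leaves behind on insertion, and because ring B never has to undergo substitution at carbon. The gain is that an eighteen-carbon octabromide falls to one symmetric C6 unit and two copies of one tribromo C6 unit, with no protecting group on the outer rings. The demand is that the carbene picks the ring B hydroxyls of 8 and of the mono-ether 9 over the outer-ring hydroxyls that the step itself creates.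

5 is traced through 4 to 3: the N2 unit on the later C1' is cut back to an amino group on the same carbon. The reason is that the carbon–nitrogen bond fixes the position of the later ether link, and the amine is one redox step from a nitro group. The demand is a diazotisation that does not displace the bromine ortho to the diazonium group.

3 is traced to 2 by exchanging the amine for a nitro group, and 2 to 1 by cutting the two C–Br bonds ortho to the hydroxyl. 1 already holds the third bromine and the para nitrogen, so the substitution pattern of the outer ring follows from the directing effect of one hydroxyl. The demand is bromination at the two ortho positions only and a nitro reduction that leaves C–Br intact.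

8 is traced to 7 by a change of oxidation level, and 7 to 6 by cutting the two C–OCH3 bonds of ring B back to C–Br. The reason is that 6 is symmetric, purchasable and already carries the two bromines that stay. The demand is that exactly two para-disposed bromides of 6 are replaced.

## Other disconnections considered

Alternative 1: the first that comes to mind.
- **Cut:** the two ring B carbon–oxygen bonds, C1–O and C4–O.
- **Forward key step:** two-fold addition–elimination of the hydroquinone 2,3,5-tribromobenzene-1,4-diol A1 on quinone 6 to give the bis(aryloxy)quinone A2, then reduction.
- **Ground for the chosen plan:** A1 offers two different hydroxyls, and the one that ionises first (between two bromines) is the one that must stay free, so the ether constitution is not secured. A1 and 6 are a hydroquinone and a quinone of similar potential and are expected to exchange hydrogen before substitution, which would scramble the oxidation levels of both partners. The cure, a hydroquinone capped at the acidic oxygen, needs a separate amine-to-phenol sequence that brings the step count to that of the chosen plan and adds a protecting group on each outer ring. The chosen plan forms the other C–O bond of each ether and creates the C4' hydroxyl in the bond-forming event.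

Alternative 2:
- **Cut:** the same ring B carbon–oxygen bonds, but at the bromine-free stage.
- **Forward key step:** copper-mediated Ullmann coupling to assemble the bromine-free tris-hydroquinone A3, then eightfold electrophilic bromination.
- **Ground for the chosen plan:** bromination would have to stop at three of the four free positions on each outer ring, and the fourth position is activated by the same ether oxygen as the third. The three hydroquinone rings are expected to be oxidised by bromine, and ipso attack at C1' para to a free hydroxyl would cleave the ether. No element of the substrate controls the count or the position of the bromines. In the chosen plan every bromine is placed by one hydroxyl-directed bromination of 1 or is bought with 6.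

Alternative 3:
- **Cut:** the carbon–carbon bonds of ring B, building it from a four-membered ring and an alkyne.
- **Forward key step:** thermal ring expansion of the 4-alkynyl-4-hydroxycyclobutenone A4 (Moore-type rearrangement) to the 2,5-bis(aryloxy)quinone A5, then bromination and reduction.
- **Ground for the chosen plan:** the sequence constructs a ring that is purchasable with its final substituents. A4 requires an organolithium addition that aryl bromides would not survive, so all eight bromines would have to be added afterwards with the selectivity problem of alternative 2. The step count would at least double.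

Key step: step 6

## Route

Step 1
Reactants: 1 3-bromo-4-nitrophenol
Product: 2 2,3,6-tribromo-4-nitrophenol
Conditions: Br2 (2.2 equiv), AcOH, 20 to 60 °C
Reagents that add atoms: bromine, BrBr
Why: Electrophilic aromatic bromination; the hydroxyl directs to its two free ortho positions, the para position is blocked by the nitro group and the remaining C–H is meta to the hydroxyl and ortho to nitro, so the reaction should stop at the tribromide.

Step 2
Reactants: 2 2,3,6-tribromo-4-nitrophenol
Product: 3 4-amino-2,3,6-tribromophenol
Conditions: SnCl2·2H2O (5 equiv), conc. HCl, EtOH, 70 °C; then aq. NaHCO3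
Reagents that add atoms: none
Why: Chemoselective nitro reduction by SnCl2 in acid, which should leave the aryl C–Br bonds untouched where catalytic hydrogenation would not; the air-sensitive aminophenol is used without delay.

Step 3
Reactants: 3 4-amino-2,3,6-tribromophenol
Product: 5 2,3,6-tribromo-4-diazocyclohexa-2,5-dien-1-one, via diazonium hydrogensulfate 4 (not isolated)
Conditions: NaNO2 (1.05 equiv), aq. H2SO4, AcOH, 0 °C; then aq. NaOAc to pH 5, 0 °C; filtered and kept cold in the dark, small scale behind a shield
Reagents that add atoms: sodium nitrite, [Na+].[O-]N=O
Why: Diazotisation of the arylamine gives 4, whose hydroxyl para to the diazonium group is strongly acidic, so buffering removes the proton and the neutral quinone diazide 5 should separate; H2SO4 is chosen over HCl so that no chloride can displace the bromine ortho to the diazonium group.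

Step 4
Reactants: 6 2,3,5,6-tetrabromocyclohexa-2,5-diene-1,4-dione (bromanil)
Product: 7 2,5-dibromo-3,6-dimethoxycyclohexa-2,5-diene-1,4-dione
Conditions: NaOMe (2.05 equiv), MeOH, 0 to 20 °C
Reagents that add atoms: sodium methoxide, [Na+].[O-]C
Why: Addition–elimination of an alkoxide on a haloquinone; the first methoxy group turns its own enone unit into a vinylogous ester and deactivates the adjacent carbon, so the second methoxide should enter para to the first, as is general for tetrahaloquinones.

Step 5
Reactants: 7 2,5-dibromo-3,6-dimethoxycyclohexa-2,5-diene-1,4-dione
Product: 8 2,5-dibromo-3,6-dimethoxybenzene-1,4-diol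
Conditions: Na2S2O4 (3 equiv), EtOAc/H2O, 20 °C, argon
Reagents that add atoms: none
Why: Dithionite reduction of a quinone to its hydroquinone, which does not touch C–Br or C–OMe bonds; 8 is kept under argon to prevent re-oxidation.

Step 6
Reactants: 8 2,5-dibromo-3,6-dimethoxybenzene-1,4-diol; 5 2,3,6-tribromo-4-diazocyclohexa-2,5-dien-1-one (2.2 equiv)
Product: 10 4,4'-[(2,5-dibromo-3,6-dimethoxy-1,4-phenylene)bis(oxy)]bis(2,3,6-tribromophenol), via mono-aryl ether 9 (not isolated)
Conditions: Rh2(OAc)4 (2 mol %), 1,2-dichloroethane, 50 to 60 °C, 5 added over 6 h, argon, dark
Reagents that add atoms: none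
Why: Rh2(OAc)4 takes up the diazo carbon of 5 and expels N2 to give an electrophilic 4-oxocyclohexa-2,5-dienylidene complex of rhodium, in which that carbon (the later C1' of an outer ring) behaves as a masked aryl cation. A free hydroxyl oxygen of ring B in 8 adds to this carbon to give an oxonium ylide; the carbon–rhodium electrons then flow into the dienone, which aromatises to a phenoxide, and the oxonium proton ends on that oxygen, so the net result is an O–H insertion that forms the O–C1' bond and sets the C4' hydroxyl free in the same event. A second molecule of 5 repeats this on the remaining ring B hydroxyl of 9 to give 10. The closest known reaction type is the carbene O–H insertion of para-quinone diazides into alcohols and phenols under Rh2(OAc)4 catalysis or on photolysis, which gives 4-alkoxy- and 4-aryloxyphenols. No ring is closed and no stereocentre is formed. The selectivity needed is ring B hydroxyl over the newly formed outer-ring hydroxyls: the ring B oxygens sit on a tetra-oxygenated ring beside one bromine and one methoxy group and should be the more basic and less shielded donors, whereas each new hydroxyl lies between two bromines on a tribromo ring, and slow addition of 5 keeps the carbene concentration low. The constitution is fixed by the partners: the diazo carbon of 5 is flanked by C–Br and C–H and its carbonyl by two C–Br, and ring B of 8 has no C–H bond, so neither C-arylation of ring B nor an isomeric ether can arise.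

Step 7
Reactants: 10 4,4'-[(2,5-dibromo-3,6-dimethoxy-1,4-phenylene)bis(oxy)]bis(2,3,6-tribromophenol)
Product: 11 2,5-dibromo-3,6-bis(2,3,5-tribromo-4-hydroxyphenoxy)benzene-1,4-diol (CNP0163357.0)
Conditions: BBr3 (8 equiv), CH2Cl2, −78 to 20 °C; then H2O, aq. Na2S2O4 wash, argon
Reagents that add atoms: none
Why: Lewis acid-mediated cleavage of aryl methyl ethers, in which bromide attacks the methyl group of the boron-complexed ether (SN2); the diaryl ether oxygens carry no sp3 carbon and the aryl C–Br bonds are inert, the excess of BBr3 covers the two free phenols, and the reductive work-up keeps ring B at the hydroquinone level.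

## Compound list

1 | 3-bromo-4-nitrophenol | Oc1cc(Br)c([N+](=O)[O-])cc1 | starting material
2 | 2,3,6-tribromo-4-nitrophenol | Oc1c(Br)c(Br)c([N+](=O)[O-])cc1Br | intermediate
3 | 4-amino-2,3,6-tribromophenol | Nc1cc(Br)c(O)c(Br)c1Br | intermediate
4 | 2,3,5-tribromo-4-hydroxybenzenediazonium hydrogensulfate | Oc1c(Br)cc([N+]#N)c(Br)c1Br.OS(=O)(=O)[O-] | intermediate
5 | 2,3,6-tribromo-4-diazocyclohexa-2,5-dien-1-one | O=C1C(Br)=CC(=[N+]=[N-])C(Br)=C1Br | intermediate
6 | 2,3,5,6-tetrabromocyclohexa-2,5-diene-1,4-dione (bromanil) | O=C1C(Br)=C(Br)C(=O)C(Br)=C1Br | starting material
7 | 2,5-dibromo-3,6-dimethoxycyclohexa-2,5-diene-1,4-dione | COC1=C(Br)C(=O)C(OC)=C(Br)C1=O | intermediate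
8 | 2,5-dibromo-3,6-dimethoxybenzene-1,4-diol | COc1c(O)c(Br)c(OC)c(O)c1Br | intermediate
9 | 2,5-dibromo-3,6-dimethoxy-4-(2,3,5-tribromo-4-hydroxyphenoxy)phenol | COc1c(O)c(Br)c(OC)c(Oc2cc(Br)c(O)c(Br)c2Br)c1Br | intermediate
10 | 4,4'-[(2,5-dibromo-3,6-dimethoxy-1,4-phenylene)bis(oxy)]bis(2,3,6-tribromophenol) | COc1c(Oc2cc(Br)c(O)c(Br)c2Br)c(Br)c(OC)c(Oc2cc(Br)c(O)c(Br)c2Br)c1Br | intermediate
11 | 2,5-dibromo-3,6-bis(2,3,5-tribromo-4-hydroxyphenoxy)benzene-1,4-diol | Oc1c(Br)cc(Oc2c(O)c(Br)c(Oc3cc(Br)c(O)c(Br)c3Br)c(O)c2Br)c(Br)c1Br | target

## Step count and least certain steps

Total step count: 7. Longest linear sequence: 5 steps (steps 1, 2, 3, 6, 7 from 1); the second branch has 2 steps (steps 4 and 5 from 6).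

**Step 6 (key step).** The most likely failure is carbene transfer to the wrong hydroxyl. As 9 and 10 build up, their outer-ring hydroxyls compete with the last ring B hydroxyl, which would lead to chain growth toward oligomeric aryl ethers. Hydrogen transfer from the hydroquinone to the carbene (redox quenching) and slow capture at the doubly ortho-substituted oxygen of 9 could also lower conversion. The fallback sets out from 2 and 6 and comes back to the route at 11; it forms the ring B carbon–oxygen bonds instead.
- 2 is O-methylated (MeI, K2CO3, DMF) to 2,3,6-tribromo-4-nitroanisole F1.
- F1 is reduced (SnCl2·2H2O, EtOH, 70 °C) to 2,3,5-tribromo-4-methoxyaniline F2.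
- F2 is diazotised (NaNO2, aq. H2SO4, 0 °C) to 2,3,5-tribromo-4-methoxybenzenediazonium hydrogensulfate F3, which is hydrolysed in boiling dilute H2SO4 to 2,3,5-tribromo-4-methoxyphenol F4.
- Two equivalents of F4 with K2CO3 in MeCN should displace two para bromides of 6 by addition–elimination to give 2,5-dibromo-3,6-bis(2,3,5-tribromo-4-methoxyphenoxy)cyclohexa-2,5-diene-1,4-dione F5.
- Na2S2O4 reduces F5 to 2,5-dibromo-3,6-bis(2,3,5-tribromo-4-methoxyphenoxy)benzene-1,4-diol F6, and BBr3 in CH2Cl2 cleaves the two methyl ethers to give 11.

**Step 3.** The likely problems are displacement of the bromine ortho to the diazonium group by water during diazotisation, incomplete diazotisation of the weakly basic and hindered amine, and loss of nitrogen from the light- and shock-sensitive diazide during isolation. The fallback sets out from 3 and comes back at 5; it makes the diazo group by condensation and elimination instead of diazotisation.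
- 3 is oxidised with aqueous FeCl3, through hydrolysis of the quinone imine, to 2,3,5-tribromocyclohexa-2,5-diene-1,4-dione F7.
- F7 is condensed with one equivalent of 4-methylbenzenesulfonohydrazide at the less hindered carbonyl (the one between C–H and C–Br) to give N'-(2,3,5-tribromo-4-oxocyclohexa-2,5-dien-1-ylidene)-4-methylbenzenesulfonohydrazide F8.
- Mild base (basic Al2O3 or dilute aq. NaOH) eliminates sulfinate from F8 and gives 5.

**Step 7.** The likely problems are acid-induced loss or migration of bromine on the electron-rich ring B in the presence of HBr, incomplete cleavage of one of the two hindered methyl ethers, and air oxidation of the hydroquinone to the quinone during work-up. The fallback sets out from 6, uses 5 as before and comes back at 11; it changes the ring B protecting group so that cleavage proceeds by ionisation at low temperature and not by bromide attack on methyl.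
- 6 is treated with NaOCH(CH3)2 in propan-2-ol to give 2,5-dibromo-3,6-di(propan-2-yloxy)cyclohexa-2,5-diene-1,4-dione F9.
- Na2S2O4 reduces F9 to 2,5-dibromo-3,6-di(propan-2-yloxy)benzene-1,4-diol F10.
- The two-fold insertion with 5 under Rh2(OAc)4 gives 4,4'-{[2,5-dibromo-3,6-di(propan-2-yloxy)-1,4-phenylene]bis(oxy)}bis(2,3,6-tribromophenol) F11.
- BCl3 in CH2Cl2 at 0 °C removes the two secondary alkyl groups and gives 11.

## Further compounds

F1 | step 6 | 2,3,6-tribromo-4-nitroanisole | COc1c(Br)c(Br)c([N+](=O)[O-])cc1Br
F2 | step 6 | 2,3,5-tribromo-4-methoxyaniline | COc1c(Br)c(Br)c(N)cc1Br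
F3 | step 6 | 2,3,5-tribromo-4-methoxybenzenediazonium hydrogensulfate | COc1c(Br)c(Br)c([N+]#N)cc1Br.OS(=O)(=O)[O-]
F4 | step 6 | 2,3,5-tribromo-4-methoxyphenol | COc1c(Br)c(Br)c(O)cc1Br
F5 | step 6 | 2,5-dibromo-3,6-bis(2,3,5-tribromo-4-methoxyphenoxy)cyclohexa-2,5-diene-1,4-dione | O=C1C(Br)=C(Oc2cc(Br)c(OC)c(Br)c2Br)C(=O)C(Br)=C1Oc1cc(Br)c(OC)c(Br)c1Br
F6 | step 6 | 2,5-dibromo-3,6-bis(2,3,5-tribromo-4-methoxyphenoxy)benzene-1,4-diol | Oc1c(Br)c(Oc2cc(Br)c(OC)c(Br)c2Br)c(O)c(Br)c1Oc1cc(Br)c(OC)c(Br)c1Br
F7 | step 3 | 2,3,5-tribromocyclohexa-2,5-diene-1,4-dione | O=C1C=C(Br)C(=O)C(Br)=C1Br
F8 | step 3 | N'-(2,3,5-tribromo-4-oxocyclohexa-2,5-dien-1-ylidene)-4-methylbenzenesulfonohydrazide | O=C1C(Br)=CC(=NNS(=O)(=O)c2ccc(C)cc2)C(Br)=C1Br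
F9 | step 7 | 2,5-dibromo-3,6-di(propan-2-yloxy)cyclohexa-2,5-diene-1,4-dione | CC(C)OC1=C(Br)C(=O)C(OC(C)C)=C(Br)C1=O
F10 | step 7 | 2,5-dibromo-3,6-di(propan-2-yloxy)benzene-1,4-diol | CC(C)Oc1c(O)c(Br)c(OC(C)C)c(O)c1Br
F11 | step 7 | 4,4'-{[2,5-dibromo-3,6-di(propan-2-yloxy)-1,4-phenylene]bis(oxy)}bis(2,3,6-tribromophenol) | CC(C)Oc1c(Oc2cc(Br)c(O)c(Br)c2Br)c(Br)c(OC(C)C)c(Oc2cc(Br)c(O)c(Br)c2Br)c1Br
A1 | alternative 1 | 2,3,5-tribromobenzene-1,4-diol | Oc1cc(Br)c(O)c(Br)c1Br
A2 | alternative 1 | 2,5-dibromo-3,6-bis(2,3,5-tribromo-4-hydroxyphenoxy)cyclohexa-2,5-diene-1,4-dione | O=C1C(Br)=C(Oc2cc(Br)c(O)c(Br)c2Br)C(=O)C(Br)=C1Oc1cc(Br)c(O)c(Br)c1Br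
A3 | alternative 2 | 2,5-bis(4-hydroxyphenoxy)benzene-1,4-diol | Oc1ccc(Oc2cc(O)c(Oc3ccc(O)cc3)cc2O)cc1
A4 | alternative 3 | 4-hydroxy-3-(4-methoxyphenoxy)-4-[(4-methoxyphenoxy)ethynyl]cyclobut-2-en-1-one | O=C1C=C(Oc2ccc(OC)cc2)C1(O)C#COc1ccc(OC)cc1
A5 | alternative 3 | 2,5-bis(4-methoxyphenoxy)cyclohexa-2,5-diene-1,4-dione | O=C1C=C(Oc2ccc(OC)cc2)C(=O)C=C1Oc1ccc(OC)cc1
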